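(The numbers in the tables are simulated for substances that don't exist, noise included.)

Saturday's run had 59 % of its electrophile left at 6.00 min and Monday's run 39 %, with the same charges apart from the protic impurity, 16 mM against 7.4 mM.

| flask | electrophile | nucleophile | free base | protic impurity | remark | time |
|---|---|---|---|---|---|---|
| Monday's | 22 mM | 23.1 mM | 26.4 mM | 7.4 mM | run made earlier |  |
| Saturday's | 22 mM | 23.1 mM | 26.4 mM | 16 mM | run made earlier |  |
| flask | 22 mM | 23.1 mM | 26.4 mM | 11.0 mM |  | 6.0 min |

| run | time / min | electrophile / % | target / % |
|---|---|---|---|
| Monday's | 1.33 | 59 | 40 |
| Monday's | 2.50 | 48 | 39 |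
| Monday's | 4.00 | 39 | 42 |
| Monday's | 5.00 | 41 | 39 |
| Monday's | 6.00 | 39 | 36 |
| Saturday's | 0.500 | 74 | 22 |
| Saturday's | 0.833 | 71 | 30 |
| Saturday's | 1.50 | 66 | 28 |
| Saturday's | 3.00 | 63 | 23 |
| Saturday's | 6.00 | 59 | 21 |

(readings scatter by 2 percentage points)

1. part of the electrophile that has reacted at 6.0 min
2. share of the unused nucleophile that is free and not bound as protonated nucleophile, at 6.0 min

- the numbers in the tables scatter with a standard deviation of 2 percentage points
- the earlier runs do not show how much of nucleophile is bound; that part of a forecast is a guess

What would have to be true of this flask's numbers for its electrophile to be used up? Counting one nucleophile for each impurity charged, the nucleophile charged must cover electrophile plus impurity, 33.0 mM, but it is 23.1 mM, so on this count it falls 9.90 mM short. So I carried one number, 55.0 %: the spare, nucleophile charged minus impurity charged, as a share of the electrophile charged. On this count nucleophile, not electrophile, is the flask's limiting reagent.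

Monday's spare was 71.4 % and the last reading of that run showed 61.0 % used; Saturday's spare was 32.3 % and the last reading of that run showed 41.0 % used, more than its spare. The spare is therefore a scale, not a sharp ceiling. A straight line between the two runs put this flask at 52.6 % used at 6.0 min. The runs do not show how much nucleophile is bound, so I committed to no number for the free share.

The forecast stood at 53 % used and 15 % free, the second with the words “This is a guess”.

The flask gave 52.8 % used and 59.0 % free.

    electrophile + nucleophile ⇌ acid set free + target (K = 0.308, k = 0.636 M⁻¹ s⁻¹)
    nucleophile + acid set free ⇌ protonated nucleophile, settled at all times (K = 13000 M⁻¹)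
    acid set free + free base ⇌ salt of the base, settled at all times (K = 13600 M⁻¹)
    target ⇌ isomer of the product (K = 10.1, k = 0.00204 s⁻¹)
    nucleophile + protic impurity → quenched reagent (k = 2.36 M⁻¹ s⁻¹)

At 6.00 min the quenched reagent in this flask stood at 10.4 mM, against 11.0 mM of impurity charged, while free nucleophile stood at 2.8 % of its charge beside 0.454 mM of protonated nucleophile. The electrophile used in this flask lay 2.2 percentage points below its spare of 55.0 %. The neighbour flask with 92 mM of nucleophile, all else held, has a spare of 368 %, and its electrophile reached 99.9 % used.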